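**Compound numbers used throughout:** 1 2,4-dibromophenol; 2 1,2-dibromoethane; 3 2,4-dibromo-1-(2-bromoethoxy)benzene; 4 2,4-dibromo-1-(ethenyloxy)benzene; 5 2,4-dibromo-1-(1,2-dibromoethoxy)benzene; 6 (Z)-2,4-dibromo-1-(2-bromoethenyloxy)benzene; 7 2,4-dibromo-1-(ethynyloxy)benzene; 8 (E)-(2-bromoethenyl)trimethylsilane; 9 Cr(CO)6; 10 (E)-2-(trimethylsilyl)ethenyllithium; 11 the lithium acylchromate; 12 the methoxy(silylvinyl)carbene complex; 13 the Cr(CO)3 complex of 14; 14 the aryl trimethylsilyl ether from the annulation; 15 its free phenol; 16 its pivalate; 17 the C4 phenol; 18 the 3,5-dibromide; 19 its methyl ether; 20 the target.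

## Analysis of the target

Target 20 is a diaryl ether in which two benzene rings are joined through one oxygen; there is no further ring and no stereocenter. Ring B is a 2,4-dibromophenyl group, and ring A, numbered from the hydroxyl carbon, carries OH at C1, the aryloxy group at C2, Br at C3, OMe at C4, Br at C5 and H at C6. The four aryl C–Br bonds rule out alkyllithium reagents, zerovalent palladium and hydrogenolysis once they are in place, and the hydroquinone monoether core is easily oxidized to a quinone. The main difficulty is that the ring A bromines flank the methoxy carbon C4, while C6, next to the free hydroxyl, carries hydrogen. That is the opposite of what bromination of the target's own phenol would give, so the C1 and C4 oxygens must be told apart and their roles exchanged for a while. A second difficulty is that ring B must hold exactly two bromines at defined positions. The strategy rests on one feature: without its two bromines, ring A is a 4-methoxyphenol with the aryloxy group on C2, beside the hydroxyl, which is the pattern that a methoxy(alkenyl)carbene ligand on chromium, a terminal alkyne and a carbonyl ligand assemble (carbene carbon to C4, carbonyl to C1, substituted alkyne carbon to C2).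

## Retrosynthetic reasoning

**Ester at C1 (20 from 19).** The last bond cut is the acyl C–O bond of a pivalate on the C1 oxygen. Keeping this oxygen acylated until the end makes it an inert, electron-poor substituent during everything done at C3, C4 and C5. The forward step is a simple transesterification.

**Methyl at C4 and bromines at C3 and C5 (19 from 18 from 17).** The O–CH3 bond and then the two C–Br bonds are cut. Both bromines are ortho to the C4 oxygen, so they are best introduced when C4 carries a free hydroxyl and C1 an ester: the phenol then directs to its two ortho positions and to nothing else. Cutting the C–Br bonds with C4 still methylated would require substitution at C3, flanked by OMe and OAr on an already deactivated ring, where ring B and C6 could compete. The forward reactions are an ortho,ortho-dibromination of a phenol and an O-methylation of a hindered, acidic phenol.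

**Exchange of the groups on the two oxygens (17 from 16 from 14).** The annulation product 14 has C4 as a methyl ether and C1 as a silyl ether. The silyl group is replaced by the pivalate (via phenol 15) and the methyl is removed, so that the free hydroxyl sits at C4. This detour costs steps. It is accepted because it turns the differentiation of the two oxygens, which the ring construction delivers, into full control of where the bromines go.

**Ring A (14 from 12 and 7).** Three bonds are cut: C3–C4, C1–C2 and C1–C6. This leaves the alkenylcarbene complex 12, which supplies C4 with its methoxy group, C5, C6 and, from a carbonyl ligand, C1 with its oxygen, and the alkyne 7, which supplies C2 and C3 and carries ring B complete with both bromines. The cut is made here because it is the only one that creates the 1,2,4-trioxygenated ring with the C1 and C4 oxygens already different. The forward reaction must insert the alkyne with its substituted carbon next to the carbonyl-derived C1. It must then close the ring and move silicon from C6 to oxygen.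

**Carbene complex (12 from 8 and 9).** The Cr=C bond and the O–CH3 bond are cut in the Fischer sense, via vinyllithium 10 and acylchromate 11. The silyl group on the vinyl unit makes the alkenyl complex handleable and later protects the C1 oxygen.

**Alkyne (7 from 4 from 3 from 1 and 2).** The triple bond is traced back, through dibromide 5 and bromovinyl ether 6, to vinyl ether 4. The vinyl group comes from the two carbons of 2, attached to the oxygen of 1 as the bromoethyl ether 3. Ring B is thus bought with its bromines in place. The forward sequence must avoid organolithium reagents and very strong unhindered amides, which would attack the aryl bromides.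

## Alternatives that were turned down

Alternative 1: All four C–Br bonds are cut at once and the C1 oxygen is traced back to a formyl group, which leads to 4-hydroxy-2-phenoxybenzaldehyde A2.
- Forward key step: four equivalents of electrophilic bromine substitute A2 at C3 and C5 of ring A and at C4′ and C2′ of ring B, which should give 3,5-dibromo-2-(2,4-dibromophenoxy)-4-hydroxybenzaldehyde A1. O-Methylation of A1 and a Baeyer–Villiger oxidation with formate cleavage would then give 20.
- For: it is by far the shortest plan, roughly half the steps of the chosen route, with ordinary reagents. On ring A of A2 the hydroxyl and the formyl group direct to the same two carbons.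
- Against: the ring B pattern of A1 depends on rates alone. The para position reacts readily, but the reaction must then take exactly one ortho position and stop before C6′, on a ring whose activating oxygen is shared with an increasingly electron-poor ring A. The later oxidation must make the aryl group migrate in an electron-poor, tetrabrominated aldehyde derived from A1, whose para methoxy group is twisted out of conjugation by two ortho bromines, so hydride migration may win and the ring carbon would then keep its carbon substituent.
- Comparison: Alternative 1 is clearly stronger on step economy and simplicity. The chosen route offers instead a ring B taken intact from 1 and ring A positions fixed by construction.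

Alternative 2: The C4–O bond is cut, so the methoxy oxygen is introduced last, on 3,5-dibromo-2-(2,4-dibromophenoxy)phenol A4.
- Forward key step: anodic oxidation of A4 in the alcohol that supplies the methoxy groups forms two C4–O bonds and should give 3,5-dibromo-2-(2,4-dibromophenoxy)-4,4-dimethoxycyclohexa-2,5-dien-1-one A3. A two-electron reduction of A3 with loss of one methoxy group would give 20.
- For: oxygenation para to a phenol is inherent to this oxidation, so the position of the new oxygen is not in doubt, and no protecting group is needed.
- Against: A4 has its ring A bromines meta to the hydroxyl, a pattern no direct bromination of a phenol gives, so the difficulty moves into the synthesis of A4. A polybrominated phenol oxidizes only at high potential. In A3 both ring A bromines sit at the β-carbons of the dienone and are open to addition–elimination by the alcohol and to loss in the reduction.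
- Comparison: Alternative 2 is more direct than the demethylation and remethylation of the chosen route for the C4 oxygen. The chosen route places the bromines by ordinary ortho direction and never has them on a dienone.

Alternative 3: Ring A is cut at C2–C3 and C5–C6 (target numbering) into the 1,3-bis(silyloxy)diene 4-(2,4-dibromophenoxy)-1-methoxy-1,3-bis(trimethylsilyloxy)buta-1,3-diene A6 and the masked methoxymalonaldehyde 1,1,2,3,3-pentamethoxypropane A7.
- Forward key step: a [3+3] cyclocondensation of A6 with A7 under a strong titanium Lewis acid closes ring A as methyl 3-(2,4-dibromophenoxy)-2-hydroxy-5-methoxybenzoate A5.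
- For: all three ring A oxygens arrive in place, ring B comes from 1, and the chemistry is metal-carbene-free, cheap and scalable, with no unstable ynol ether. A6 and A7 are both simple, acyclic building blocks.
- Against: A5 carries an ester carbon at C6, where the target has hydrogen. Removing it means saponification and decarboxylation of a salicylic acid under forcing conditions that suit aryl bromides poorly. The free hydroxyl of A5 is the C1 hydroxyl, so the C3/C5 bromination problem remains and the same oxygen-role exchange is still needed.
- Comparison: Alternative 3 is stronger on the practicality of the ring-forming step. The chosen route gives ring A with hydrogen at C6 and the C1 oxygen already protected, so no carbon has to be excised.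

Key step: step 5

Assumption: the diaryl ether axis is taken as freely rotating at room temperature (the target is achiral), and 8 is taken as a purchasable reagent.

## Route

Step 1
Reactants: 1 2,4-dibromophenol; 2 1,2-dibromoethane
Product: 3 2,4-dibromo-1-(2-bromoethoxy)benzene
Conditions: K2CO3 (2 equiv), 2 (5 equiv), MeCN, reflux
Reagents that add atoms: none
Why: Williamson ether synthesis (SN2); the acidic phenol is fully deprotonated by K2CO3 and the large excess of 2 suppresses the second substitution to the bis(aryloxy)ethane.

Step 2
Reactants: 3 2,4-dibromo-1-(2-bromoethoxy)benzene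
Product: 4 2,4-dibromo-1-(ethenyloxy)benzene
Conditions: KOt-Bu (1.5 equiv), THF, 0 °C to rt
Reagents that add atoms: none
Why: E2 dehydrobromination of a 2-bromoethyl aryl ether with a hindered alkoxide, the standard access to aryl vinyl ethers; the aryl bromides are inert to KOt-Bu in THF at this temperature.

Step 3
Reactants: 4 2,4-dibromo-1-(ethenyloxy)benzene
Product: 7 2,4-dibromo-1-(ethynyloxy)benzene, via 2,4-dibromo-1-(1,2-dibromoethoxy)benzene 5 (not isolated), via (Z)-2,4-dibromo-1-(2-bromoethenyloxy)benzene 6 (not isolated)
Conditions: Br2 (1.0 equiv), CH2Cl2, −78 °C; solvent exchange to THF at 0 °C; KN(SiMe3)2 (3.2 equiv), THF, −78 to −30 °C; NH4Cl (aq) at −78 °C; 7 kept as a cold solution and used at once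
Reagents that add atoms: none
Why: Bromine adds across the electron-rich vinyl ether much faster than it substitutes the deactivated ring B, and the dibromide 5 then loses HBr twice under a non-nucleophilic amide (E2, the second loss an anti elimination from the Z-bromovinyl ether 6), the classical dehydrohalogenation route to ynol ethers. KN(SiMe3)2 is chosen because, unlike alkyllithium reagents or NaNH2, it should neither exchange nor metalate the aryl bromides at low temperature; the excess holds 7 as its acetylide until the cold quench.

Step 4
Reactants: 8 (E)-(2-bromoethenyl)trimethylsilane; 9 chromium hexacarbonyl, Cr(CO)6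
Product: 12 pentacarbonyl[(2E)-1-methoxy-3-(trimethylsilyl)prop-2-en-1-ylidene]chromium, via (E)-2-(trimethylsilyl)ethenyllithium 10 (not isolated), via lithium acylpentacarbonylchromate 11 (not isolated)
Conditions: t-BuLi (2.0 equiv), Et2O, −78 °C; Cr(CO)6, Et2O, −78 to 0 °C; MeOTf, CH2Cl2, 0 °C to rt
Reagents that add atoms: methyl trifluoromethanesulfonate, COS(=O)(=O)C(F)(F)F
Why: Fischer carbene synthesis: bromine–lithium exchange with retention of the E geometry, addition of the vinyllithium 10 to a carbonyl ligand of Cr(CO)6, and O-methylation of the acylchromate 11 by a hard methylating agent; the trans silyl group makes the alkenyl complex of zerovalent chromium stable enough to handle.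

Step 5
Reactants: 12 pentacarbonyl[(2E)-1-methoxy-3-(trimethylsilyl)prop-2-en-1-ylidene]chromium; 7 2,4-dibromo-1-(ethynyloxy)benzene
Product: 14 [2-(2,4-dibromophenoxy)-4-methoxyphenoxy]trimethylsilane, via tricarbonylchromium arene complex 13 (not isolated)
Conditions: 7 (1.5 equiv, slow addition), THF (0.05 M), 50 °C, Ar; then air, Et2O, rt, daylight; filtration through Celite and neutral alumina
Reagents that add atoms: none
Why: Proposed new method: the closest known reaction type is the Dötz benzannulation of alkenyl(methoxy)carbene complexes of zerovalent chromium with terminal alkynes, including trans-2-silylvinyl complexes that give O-silylated 4-methoxyphenols, but an aryl ethynyl ether has not been shown as the alkyne partner. Thermal loss of one carbonyl ligand from 12 opens a site for 7; insertion of the alkyne into the Cr=C bond forms C3–C4 and leaves the aryloxy-bearing carbon on chromium, and carbonyl insertion then forms C1–C2 and gives a chromium-bound dienylketene. Ring A closes by 6π electrocyclization of this ketene (bond C1–C6, overall a [3+2+1] assembly). The resulting 6-silylcyclohexa-2,4-dienone aromatizes by a 1,3 shift of silicon from C6 to the carbonyl oxygen, so the arene complex 13 carries the C1 oxygen as its silyl ether, and air then releases 14 from chromium. No stereocenter is formed. The step needs one regiochemical outcome, the substituted alkyne carbon next to the carbonyl-derived C1: the unsubstituted alkyne terminus is the small end and bonds to the carbene carbon, and the aryloxy oxygen stabilizes the new carbene carbon on chromium, so steric and electronic preferences act in the same sense. It also needs phenol formation to win over cyclopentannulation and over oligomerization of the ynol ether; an alkenyl(methoxy) complex of chromium in THF at moderate temperature is the combination most inclined to insert a carbonyl ligand, and slow addition keeps the concentration of 7 low.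

Step 6
Reactants: 14 [2-(2,4-dibromophenoxy)-4-methoxyphenoxy]trimethylsilane
Product: 16 2-(2,4-dibromophenoxy)-4-methoxyphenyl 2,2-dimethylpropanoate, via 2-(2,4-dibromophenoxy)-4-methoxyphenol 15 (not isolated)
Conditions: K2CO3 (cat.), MeOH, rt; evaporation, toluene azeotrope; PivCl (1.5 equiv), Et3N, DMAP (cat.), CH2Cl2, 0 °C to rt
Reagents that add atoms: pivaloyl chloride, CC(C)(C)C(Cl)=O
Why: Base-catalysed methanolysis removes the labile aryl trimethylsilyl ether, and DMAP-catalysed acylation of phenol 15 puts a robust, electron-withdrawing ester on the C1 oxygen, which switches off its directing power for step 8.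

Step 7
Reactants: 16 2-(2,4-dibromophenoxy)-4-methoxyphenyl 2,2-dimethylpropanoate
Product: 17 2-(2,4-dibromophenoxy)-4-hydroxyphenyl 2,2-dimethylpropanoate
Conditions: BBr3 (2.5 equiv), CH2Cl2, −78 to 0 °C; then H2O, 0 °C
Reagents that add atoms: none
Why: Lewis-acid cleavage of an aryl methyl ether, in which bromide attacks the methyl group of the boron-bound ether; the diaryl ether offers no alkyl carbon for attack and the hindered aryl pivalate should survive at low temperature.

Step 8
Reactants: 17 2-(2,4-dibromophenoxy)-4-hydroxyphenyl 2,2-dimethylpropanoate
Product: 18 3,5-dibromo-2-(2,4-dibromophenoxy)-4-hydroxyphenyl 2,2-dimethylpropanoate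
Conditions: NBS (2.05 equiv), i-Pr2NH (10 mol %), CH2Cl2, 0 °C to rt
Reagents that add atoms: N-bromosuccinimide, O=C1CCC(=O)N1Br
Why: Electrophilic aromatic bromination of a phenol; the amine/NBS system delivers bromine to both positions ortho to the free C4 hydroxyl (C3 and C5), while C6 is ortho only to the deactivated ester oxygen and ring B is a doubly brominated, weakly activated ring.

Step 9
Reactants: 18 3,5-dibromo-2-(2,4-dibromophenoxy)-4-hydroxyphenyl 2,2-dimethylpropanoate
Product: 19 3,5-dibromo-2-(2,4-dibromophenoxy)-4-methoxyphenyl 2,2-dimethylpropanoate
Conditions: MeI (3 equiv), K2CO3 (2 equiv), DMF, rt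
Reagents that add atoms: iodomethane, CI
Why: Williamson O-methylation; the 2,6-dibromophenol is acidic enough for K2CO3 and its hindered phenoxide still reacts with the small electrophile, while the pivalate, para to the phenoxide, cannot migrate.

Step 10
Reactants: 19 3,5-dibromo-2-(2,4-dibromophenoxy)-4-methoxyphenyl 2,2-dimethylpropanoate
Product: 20 3,5-dibromo-2-(2,4-dibromophenoxy)-4-methoxyphenol (target)
Conditions: NaOMe (3 equiv), MeOH/THF 1:1, 0 °C to rt; then 1 M HCl
Reagents that add atoms: none
Why: Transesterification of the aryl ester by methoxide, with the aryloxide as a good leaving group; the aryl bromides, the methyl ether and the diaryl ether are inert to NaOMe at room temperature.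

## Compound list

1 | 2,4-dibromophenol | Oc1ccc(Br)cc1Br | starting material
2 | 1,2-dibromoethane | BrCCBr | starting material
3 | 2,4-dibromo-1-(2-bromoethoxy)benzene | BrCCOc1ccc(Br)cc1Br | intermediate
4 | 2,4-dibromo-1-(ethenyloxy)benzene | C=COc1ccc(Br)cc1Br | intermediate
5 | 2,4-dibromo-1-(1,2-dibromoethoxy)benzene (racemic, not isolated) | BrCC(Br)Oc1ccc(Br)cc1Br | intermediate
6 | (Z)-2,4-dibromo-1-(2-bromoethenyloxy)benzene (expected main isomer, not isolated) | Br/C=C\Oc1ccc(Br)cc1Br | intermediate
7 | 2,4-dibromo-1-(ethynyloxy)benzene | C#COc1ccc(Br)cc1Br | intermediate
8 | (E)-(2-bromoethenyl)trimethylsilane | C[Si](C)(C)/C=C/Br | starting material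
9 | chromium hexacarbonyl, Cr(CO)6 | O=C=[Cr](=C=O)(=C=O)(=C=O)(=C=O)=C=O | starting material
10 | (E)-2-(trimethylsilyl)ethenyllithium (not isolated) | [Li]/C=C/[Si](C)(C)C | intermediate
11 | lithium pentacarbonyl[(2E)-1-oxido-3-(trimethylsilyl)prop-2-en-1-ylidene]chromate (not isolated) | [Li+].[O-]C(/C=C/[Si](C)(C)C)=[Cr](=C=O)(=C=O)(=C=O)(=C=O)=C=O | intermediate
12 | pentacarbonyl[(2E)-1-methoxy-3-(trimethylsilyl)prop-2-en-1-ylidene]chromium | COC(/C=C/[Si](C)(C)C)=[Cr](=C=O)(=C=O)(=C=O)(=C=O)=C=O | intermediate
13 | tricarbonyl{hexahapto-[2-(2,4-dibromophenoxy)-4-methoxyphenoxy]trimethylsilane}chromium, metal on ring A (not isolated) | COc1ccc(O[Si](C)(C)C)c(Oc2ccc(Br)cc2Br)c1.O=C=[Cr](=C=O)=C=O | intermediate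
14 | [2-(2,4-dibromophenoxy)-4-methoxyphenoxy]trimethylsilane | COc1ccc(O[Si](C)(C)C)c(Oc2ccc(Br)cc2Br)c1 | intermediate
15 | 2-(2,4-dibromophenoxy)-4-methoxyphenol (not isolated) | COc1ccc(O)c(Oc2ccc(Br)cc2Br)c1 | intermediate
16 | 2-(2,4-dibromophenoxy)-4-methoxyphenyl 2,2-dimethylpropanoate | COc1ccc(OC(=O)C(C)(C)C)c(Oc2ccc(Br)cc2Br)c1 | intermediate
17 | 2-(2,4-dibromophenoxy)-4-hydroxyphenyl 2,2-dimethylpropanoate | Oc1ccc(OC(=O)C(C)(C)C)c(Oc2ccc(Br)cc2Br)c1 | intermediate
18 | 3,5-dibromo-2-(2,4-dibromophenoxy)-4-hydroxyphenyl 2,2-dimethylpropanoate | Oc1c(Br)cc(OC(=O)C(C)(C)C)c(Oc2ccc(Br)cc2Br)c1Br | intermediate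
19 | 3,5-dibromo-2-(2,4-dibromophenoxy)-4-methoxyphenyl 2,2-dimethylpropanoate | COc1c(Br)cc(OC(=O)C(C)(C)C)c(Oc2ccc(Br)cc2Br)c1Br | intermediate
20 | 3,5-dibromo-2-(2,4-dibromophenoxy)-4-methoxyphenol | COc1c(Br)cc(O)c(Oc2ccc(Br)cc2Br)c1Br | target

## Step count and the least certain steps

Total: 10 steps. Longest linear sequence: 9 steps (1, 2, 3, 5, 6, 7, 8, 9, 10, from 2,4-dibromophenol 1); the carbene complex enters through the single step 4.

**Step 5 (key step).**
- Risk: the ynol ether may be consumed by oligomerization on chromium. The sequence may also stall after the first insertion, because the new carbene carbon is stabilized by its aryloxy group and may insert a carbonyl ligand only slowly. Conjugate addition of the electron-rich alkyne to the unsaturated carbene ligand is a further diversion. Loss of regiocontrol is the less likely failure.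
- Fallback (known chemistry, gives up the ring construction): 2,4-dibromophenol 1 is coupled with commercial 2-fluoro-4-methoxybenzaldehyde (COc1ccc(C=O)c(F)c1) by nucleophilic aromatic substitution (Cs2CO3, DMAc, 120 °C), giving 2-(2,4-dibromophenoxy)-4-methoxybenzaldehyde F1. Baeyer–Villiger oxidation (mCPBA, CH2Cl2) gives 2-(2,4-dibromophenoxy)-4-methoxyphenyl formate F2. Methanolysis (K2CO3, MeOH) gives phenol 15, where the route is rejoined and the acylation of step 6 leads to 16.

**Step 3.**
- Risk: the aryloxyalkyne may decompose or oligomerize during warm-up and handling. If the temperature drifts, the amide base may deprotonate ring B between its bromines, followed by halogen migration or aryne formation.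
- Fallback: the two eliminations are separated and the second uses a different kind of base. Dibromide 5 is treated with one equivalent of KN(SiMe3)2 at −78 °C and the stable bromovinyl ether 6 is isolated. Its anti elimination is then carried out with Bu4NF trihydrate in DMF, where fluoride acts as a weak, non-metalating base, and the resulting solution of 7 goes directly into step 5. The fallback sets out from 5 and returns at 7 without a new compound.

**Step 7.**
- Risk: partial cleavage of the pivalate by BBr3 or by HBr during the quench, which would free both hydroquinone oxygens and erase their differentiation.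
- Fallback: a sulfonate replaces the ester. Phenol 15 is converted (MsCl, Et3N, CH2Cl2) into 2-(2,4-dibromophenoxy)-4-methoxyphenyl methanesulfonate F3, which is inert to BBr3. Demethylation gives 2-(2,4-dibromophenoxy)-4-hydroxyphenyl methanesulfonate F4. Dibromination as in step 8 gives 3,5-dibromo-2-(2,4-dibromophenoxy)-4-hydroxyphenyl methanesulfonate F5. Methylation as in step 9 gives 3,5-dibromo-2-(2,4-dibromophenoxy)-4-methoxyphenyl methanesulfonate F6. Hydrolysis (KOH, MeOH/H2O, 60 °C, then acid) returns to the route at target 20.

**Step 8.**
- Risk: the second bromination, at C3 between the hydroxyl and the aryloxy group, is slower than the first at C5. While two equivalents of electrophile are present, substitution at C6′ of ring B or oxidative loss of the acyl group towards a quinone may compete.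
- Fallback: the two brominations are separated. Pivalate 16 is monobrominated under methoxy and aryloxy direction (NBS, 1 equiv, MeCN) at C5, giving 5-bromo-2-(2,4-dibromophenoxy)-4-methoxyphenyl 2,2-dimethylpropanoate F7. Demethylation with BBr3 gives 5-bromo-2-(2,4-dibromophenoxy)-4-hydroxyphenyl 2,2-dimethylpropanoate F8. A single equivalent of NBS with the amine catalyst then brominates the only remaining position ortho to the hydroxyl and returns to the route at 18.

## Further compounds

F1 | step 5 | 2-(2,4-dibromophenoxy)-4-methoxybenzaldehyde | COc1ccc(C=O)c(Oc2ccc(Br)cc2Br)c1
F2 | step 5 | 2-(2,4-dibromophenoxy)-4-methoxyphenyl formate | COc1ccc(OC=O)c(Oc2ccc(Br)cc2Br)c1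
F0 | step 3 | none | none
F3 | step 7 | 2-(2,4-dibromophenoxy)-4-methoxyphenyl methanesulfonate | COc1ccc(OS(C)(=O)=O)c(Oc2ccc(Br)cc2Br)c1
F4 | step 7 | 2-(2,4-dibromophenoxy)-4-hydroxyphenyl methanesulfonate | Oc1ccc(OS(C)(=O)=O)c(Oc2ccc(Br)cc2Br)c1
F5 | step 7 | 3,5-dibromo-2-(2,4-dibromophenoxy)-4-hydroxyphenyl methanesulfonate | Oc1c(Br)cc(OS(C)(=O)=O)c(Oc2ccc(Br)cc2Br)c1Br
F6 | step 7 | 3,5-dibromo-2-(2,4-dibromophenoxy)-4-methoxyphenyl methanesulfonate | COc1c(Br)cc(OS(C)(=O)=O)c(Oc2ccc(Br)cc2Br)c1Br
F7 | step 8 | 5-bromo-2-(2,4-dibromophenoxy)-4-methoxyphenyl 2,2-dimethylpropanoate | COc1cc(Oc2ccc(Br)cc2Br)c(OC(=O)C(C)(C)C)cc1Br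
F8 | step 8 | 5-bromo-2-(2,4-dibromophenoxy)-4-hydroxyphenyl 2,2-dimethylpropanoate | Oc1cc(Oc2ccc(Br)cc2Br)c(OC(=O)C(C)(C)C)cc1Br
A1 | alternative 1 | 3,5-dibromo-2-(2,4-dibromophenoxy)-4-hydroxybenzaldehyde | O=Cc1cc(Br)c(O)c(Br)c1Oc1ccc(Br)cc1Br
A2 | alternative 1 | 4-hydroxy-2-phenoxybenzaldehyde | O=Cc1ccc(O)cc1Oc1ccccc1
A3 | alternative 2 | 3,5-dibromo-2-(2,4-dibromophenoxy)-4,4-dimethoxycyclohexa-2,5-dien-1-one | COC1(OC)C(Br)=CC(=O)C(Oc2ccc(Br)cc2Br)=C1Br
A4 | alternative 2 | 3,5-dibromo-2-(2,4-dibromophenoxy)phenol | Oc1cc(Br)cc(Br)c1Oc1ccc(Br)cc1Br
A5 | alternative 3 | methyl 3-(2,4-dibromophenoxy)-2-hydroxy-5-methoxybenzoate | COC(=O)c1cc(OC)cc(Oc2ccc(Br)cc2Br)c1O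
A6 | alternative 3 | 4-(2,4-dibromophenoxy)-1-methoxy-1,3-bis(trimethylsilyloxy)buta-1,3-diene (double-bond geometry not specified) | COC(O[Si](C)(C)C)=CC(O[Si](C)(C)C)=COc1ccc(Br)cc1Br
A7 | alternative 3 | 1,1,2,3,3-pentamethoxypropane | COC(OC)C(OC)C(OC)OC
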